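Q was your question, and your hunch was that it simply climbs towards the D charged. The dusk readings of this same flask say how far short of that it should stand at 2.5 h.

- dusk: G 20 mM; D 14 mM; the very flask that is asked about, followed so far
- flask: G 20 mM; D 14.0 mM; time 2.5 h

- dusk (time / min: Q / %, X / %): 8.00: 12.0, 6.9; 20.0: 19.7, 10.4; 40.0: 27.5, 12.1; 60.0: 31.2, 12.6

(each reading ± 0.5 percentage points)

1. how much Q the flask holds at 2.5 h, in percent of the G charged
2. how much X the flask holds at 2.5 h, in percent of the G charged
3. how much L the flask holds at 2.5 h, in percent of the G charged
4. concentration of D at 2.5 h, in mM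

- steps thought possible: G + D -> L; G + D <-> X; G + D -> Q

D is the limiting reagent in this flask, 14.0 mM against 20 mM of G. That makes it 70.0% of the G charged, and in those units Q + L + X + free D stays 70.0%. If Q and L both form at rates proportional to [G][D], their ratio stays frozen from the first minute.

Between the first window, up to 8.00 min, and the one from 40.0 min to 60.0 min, Q's mean rate falls to 0.123 of its early value, and on that assumption so does [G][D]. We neglect L in the first window and take Q and X at half their first readings. Since G minus D stays 30 percentage points, free D in the later window comes to 15.0%. The balance then gives 0.452 for the split s, the L made per Q made, our selectivity factor. It is a soft reading: Q rises 3.7 points in that window against a scatter of 0.5 points. Guessing X plus free D together at 2.5 h at the size of the last X reading, 12.6%, we commit to Q 39.5% and L 17.9%.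

The forecast gives Q 37.3%, X 10.4%, L 18.7% and D 0.75 mM, with “L forms at about half the rate of Q”.

This flask gives Q 39.3%, X 10.1%, L 15.2% and D 1.09 mM.

    G + D → L (k = 0.00890 /M/s)
    G + D ⇌ X (K = 110 /M, k = 0.0130 /M/s)
    G + D → Q (k = 0.0230 /M/s)

This flask's L lies below ours, with L/Q at 0.387 against our s of 0.452. In the neighbour flask with 80 mM of G, the D used up, less its X and divided by 1.45, gives Q 10.3%, and that flask holds 10.8%. This flask is not at rest at 2.5 h: as it stands then, its slowest mode has a half-life of 2.56 h. Ten times the asked time, 25.0 h, leaves X 0.0291% and D 0.00348 mM, while L reaches 19.5% and Q gains 11 points to stand at 50.4%.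

(All runs are simulated with constants of no real substance.)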